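**Retrosynthetic overview**

1. Target 20 ⇒ ester 19: the C3 hydroxymethyl group comes from a methyl ester by hydride reduction.
2. 19 ⇒ diazo ester 17: C2–C3 is cut. A rhodium carbene at C3 inserts into the benzylic C–H of a ring A benzyl ether and closes the oxolane, the only ring made in the route.
3. Feature used: oxolane C2 is both benzylic to ring A and α to O1. In the open-chain ether this C–H is the most activated one and lies 1,5 to C3; the C4 centre steers C2 and C3.
4. 17 ⇒ methyl ester 15 (Claisen benzoylation, deacylative diazo transfer) ⇒ alkene 11 (oxidative cleavage) ⇒ alcohol 8 + chloride 9 (etherification).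
5. 8 ⇒ imide 4 + allyl bromide 5: the single stereocentre (future C4) is set by auxiliary-controlled allylation; 4 comes from acid 1 and oxazolidinone 2.

Key step: step 9

Remark: ring A is the aryl group on C2, ring B the aryl group of the C4 benzyl substituent, and the oxolane is numbered O1, C2, C3, C4, C5; salts of products that are only protonated on work-up are not numbered.

**Route**

Step 1
Reactants: 1 3-(3,4,5-trimethoxyphenyl)propanoic acid; 2 (4S)-4-benzyl-1,3-oxazolidin-2-one
Product: 4 (4S)-4-benzyl-3-[3-(3,4,5-trimethoxyphenyl)propanoyl]-1,3-oxazolidin-2-one, via mixed pivalic anhydride 3 (not isolated)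
Conditions: t-BuCOCl, Et3N, THF, −20 °C; then 2, LiCl, −20 °C → rt
Reagents that add atoms: none
Why: Mixed-anhydride N-acylation: pivaloyl chloride activates 1 as anhydride 3, and the LiCl-activated oxazolidinone nitrogen attacks its less hindered carbonyl; no stereocentre is formed.

Step 2
Reactants: 4 (4S)-4-benzyl-3-[3-(3,4,5-trimethoxyphenyl)propanoyl]-1,3-oxazolidin-2-one; 5 3-bromoprop-1-ene
Product: 7 (4S)-4-benzyl-3-{(2S)-2-[(3,4,5-trimethoxyphenyl)methyl]pent-4-enoyl}-1,3-oxazolidin-2-one, via sodium (Z)-enolate 6 (not isolated)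
Conditions: NaN(SiMe3)2, THF, −78 °C; then 5, −78 → −40 °C
Reagents that add atoms: none
Why: Evans alkylation: the chelated sodium (Z)-enolate 6 is open to allyl bromide only on the face away from the benzyl group of the auxiliary, which should set the new centre (the future C4) as S.

Step 3
Reactants: 7 (4S)-4-benzyl-3-{(2S)-2-[(3,4,5-trimethoxyphenyl)methyl]pent-4-enoyl}-1,3-oxazolidin-2-one
Product: 8 (2S)-2-[(3,4,5-trimethoxyphenyl)methyl]pent-4-en-1-ol
Conditions: LiBH4, H2O (1 equiv), Et2O, 0 °C
Reagents that add atoms: none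
Why: Reductive cleavage of the imide: hydride attacks the exocyclic carbonyl, giving the primary alcohol and freeing auxiliary 2, while the alkene and the stereocentre are untouched.

Step 4
Reactants: 8 (2S)-2-[(3,4,5-trimethoxyphenyl)methyl]pent-4-en-1-ol; 9 5-(chloromethyl)-1,2,3-trimethoxybenzene
Product: 11 5-[(2S)-2-{[(3,4,5-trimethoxyphenyl)methoxy]methyl}pent-4-en-1-yl]-1,2,3-trimethoxybenzene, via sodium alkoxide 10 (not isolated)
Conditions: NaH, DMF, 0 °C; then 9, Bu4NI (cat.), 0 °C → rt
Reagents that add atoms: none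
Why: Williamson ether synthesis: the primary alkoxide 10 displaces the benzylic chloride by SN2 under iodide catalysis, installing the ring A benzyl ether without involving the stereocentre.

Step 5
Reactants: 11 5-[(2S)-2-{[(3,4,5-trimethoxyphenyl)methoxy]methyl}pent-4-en-1-yl]-1,2,3-trimethoxybenzene
Product: 13 (3R)-4-(3,4,5-trimethoxyphenyl)-3-{[(3,4,5-trimethoxyphenyl)methoxy]methyl}butanal, via vicinal diol 12 (not isolated)
Conditions: OsO4 (2 mol %), NaIO4, 2,6-lutidine, dioxane/H2O 3:1, rt
Reagents that add atoms: osmium tetroxide, O=[Os](=O)(=O)=O (delivers the oxygen); sodium periodate, [Na+].[O-]I(=O)(=O)=O (restores it)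
Why: Lemieux–Johnson oxidation: OsO4 dihydroxylates the terminal alkene to diol 12 and periodate cleaves it to the aldehyde, conditions under which the arenes and the benzylic ether are inert and which avoid ozone.

Step 6
Reactants: 13 (3R)-4-(3,4,5-trimethoxyphenyl)-3-{[(3,4,5-trimethoxyphenyl)methoxy]methyl}butanal
Product: 15 methyl (3R)-4-(3,4,5-trimethoxyphenyl)-3-{[(3,4,5-trimethoxyphenyl)methoxy]methyl}butanoate, via carboxylic acid 14 (not isolated)
Conditions: NaClO2, NaH2PO4, 2-methylbut-2-ene, t-BuOH/H2O, 0 °C → rt; then MeI, K2CO3, DMF, rt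
Reagents that add atoms: sodium chlorite, [Na+].[O-]Cl=O (one oxygen); iodomethane, CI (methyl group)
Why: Pinnick oxidation to acid 14, with 2-methylbut-2-ene trapping hypochlorous acid so that the electron-rich rings are not chlorinated, followed by O-methylation of the carboxylate.

Step 7
Reactants: 15 methyl (3R)-4-(3,4,5-trimethoxyphenyl)-3-{[(3,4,5-trimethoxyphenyl)methoxy]methyl}butanoate
Product: 16 methyl (3R)-2-benzoyl-4-(3,4,5-trimethoxyphenyl)-3-{[(3,4,5-trimethoxyphenyl)methoxy]methyl}butanoate (both C2 epimers)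
Conditions: NaH, PhCO2Me, DME, 85 °C; AcOH quench
Reagents that add atoms: methyl benzoate, COC(=O)c1ccccc1 (benzoyl group)
Why: Crossed Claisen condensation: the ester enolate is acylated by non-enolisable methyl benzoate and the equilibrium is pulled over by the stabilised β-keto ester enolate; the C2 epimers converge in the next step.

Step 8
Reactants: 16 methyl (3R)-2-benzoyl-4-(3,4,5-trimethoxyphenyl)-3-{[(3,4,5-trimethoxyphenyl)methoxy]methyl}butanoate
Product: 17 methyl (3R)-2-diazo-4-(3,4,5-trimethoxyphenyl)-3-{[(3,4,5-trimethoxyphenyl)methoxy]methyl}butanoate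
Conditions: 4-O2NC6H4SO2N3, DBU, CH2Cl2, 0 °C → rt
Reagents that add atoms: 4-nitrobenzenesulfonyl azide, [N-]=[N+]=NS(=O)(=O)c1ccc(cc1)[N+](=O)[O-] (two nitrogen atoms)
Why: Deacylative Regitz diazo transfer: the enolate of the 2-substituted β-keto ester adds to the sulfonyl azide and the adduct fragments with transfer of the benzoyl group to the sulfonamide nitrogen, leaving the α-diazo ester with the adjacent stereocentre intact.

Step 9
Reactants: 17 methyl (3R)-2-diazo-4-(3,4,5-trimethoxyphenyl)-3-{[(3,4,5-trimethoxyphenyl)methoxy]methyl}butanoate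
Product: 19 methyl (2S,3S,4R)-2-(3,4,5-trimethoxyphenyl)-4-[(3,4,5-trimethoxyphenyl)methyl]oxolane-3-carboxylate, via rhodium carbene 18 (not isolated)
Conditions: Rh2(O2CCMe3)4 (1 mol %), CH2Cl2, −78 °C, slow addition of 17, then slowly to −20 °C
Reagents that add atoms: none
Why: Rh2(O2CCMe3)4 (divalent rhodium) expels N2 from 17 to give the electrophilic carbene 18, whose vacant p orbital at C3 takes up hydride from the ring A benzylic C–H next to oxygen while the C2–C3 bond forms in the same three-centre event, the new bond taking the place of the departing hydrogen. The closest known reaction type is the dirhodium-carboxylate-catalysed 1,5 C–H insertion of α-alkyl α-diazo esters into ether C–H bonds, which gives 2-substituted oxolane-3-carboxylates. The oxolane is closed by C2–C3 bond formation across the chain C3–C4–C5–O1–C2, through a chair-like six-membered transition state that counts the migrating hydrogen. C2 is controlled by the existing C4 centre, since the C4 benzyl group and the C2 aryl group both lie equatorial in that chair and so end trans on the ring; C3 is set in the same event, because hydride arrives on the carbene face on the side of C4–H while the ester points outward, leaving the ester cis to the C4 benzyl group and trans to the C2 aryl group. The step needs site selectivity for this C–H bond over a 1,2-hydride shift from C4–H and over attack on ring B; the double activation of the C–H bond, the bulky and electron-rich pivalate ligands and the low temperature are relied on to secure it.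

Step 10
Reactants: 19 methyl (2S,3S,4R)-2-(3,4,5-trimethoxyphenyl)-4-[(3,4,5-trimethoxyphenyl)methyl]oxolane-3-carboxylate
Product: 20 [(2S,3R,4R)-2-(3,4,5-trimethoxyphenyl)-4-[(3,4,5-trimethoxyphenyl)methyl]oxolan-3-yl]methanol
Conditions: LiAlH4, THF, 0 °C; then H2O, aq. NaOH
Reagents that add atoms: none
Why: Hydride reduction of the methyl ester to the primary alcohol, fast enough at 0 °C that C3 should not enolise, so all three stereocentres are carried through (the C3 descriptor changes from S to R only because the priorities change).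

**Compound list**

1 | 3-(3,4,5-trimethoxyphenyl)propanoic acid | COc1cc(CCC(=O)O)cc(OC)c1OC | starting material
2 | (4S)-4-benzyl-1,3-oxazolidin-2-one | O=C1OC[C@H](Cc2ccccc2)N1 | starting material
3 | 2,2-dimethylpropanoic 3-(3,4,5-trimethoxyphenyl)propanoic anhydride | COc1cc(CCC(=O)OC(=O)C(C)(C)C)cc(OC)c1OC | intermediate
4 | (4S)-4-benzyl-3-[3-(3,4,5-trimethoxyphenyl)propanoyl]-1,3-oxazolidin-2-one | COc1cc(CCC(=O)N2[C@@H](Cc3ccccc3)COC2=O)cc(OC)c1OC | intermediate
5 | 3-bromoprop-1-ene | C=CCBr | starting material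
6 | sodium (1Z)-1-[(4S)-4-benzyl-2-oxo-1,3-oxazolidin-3-yl]-3-(3,4,5-trimethoxyphenyl)prop-1-en-1-olate | [Na+].[O-]/C(=C\Cc1cc(OC)c(OC)c(OC)c1)N1[C@@H](Cc2ccccc2)COC1=O | intermediate
7 | (4S)-4-benzyl-3-{(2S)-2-[(3,4,5-trimethoxyphenyl)methyl]pent-4-enoyl}-1,3-oxazolidin-2-one | C=CC[C@@H](Cc1cc(OC)c(OC)c(OC)c1)C(=O)N1[C@@H](Cc2ccccc2)COC1=O | intermediate
8 | (2S)-2-[(3,4,5-trimethoxyphenyl)methyl]pent-4-en-1-ol | C=CC[C@@H](Cc1cc(OC)c(OC)c(OC)c1)CO | intermediate
9 | 5-(chloromethyl)-1,2,3-trimethoxybenzene | COc1cc(CCl)cc(OC)c1OC | starting material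
10 | sodium (2S)-2-[(3,4,5-trimethoxyphenyl)methyl]pent-4-en-1-olate | [Na+].C=CC[C@@H](Cc1cc(OC)c(OC)c(OC)c1)C[O-] | intermediate
11 | 5-[(2S)-2-{[(3,4,5-trimethoxyphenyl)methoxy]methyl}pent-4-en-1-yl]-1,2,3-trimethoxybenzene | C=CC[C@@H](Cc1cc(OC)c(OC)c(OC)c1)COCc1cc(OC)c(OC)c(OC)c1 | intermediate
12 | (4R)-5-(3,4,5-trimethoxyphenyl)-4-{[(3,4,5-trimethoxyphenyl)methoxy]methyl}pentane-1,2-diol (both C2 epimers) | OCC(O)C[C@@H](Cc1cc(OC)c(OC)c(OC)c1)COCc1cc(OC)c(OC)c(OC)c1 | intermediate
13 | (3R)-4-(3,4,5-trimethoxyphenyl)-3-{[(3,4,5-trimethoxyphenyl)methoxy]methyl}butanal | O=CC[C@@H](Cc1cc(OC)c(OC)c(OC)c1)COCc1cc(OC)c(OC)c(OC)c1 | intermediate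
14 | (3R)-4-(3,4,5-trimethoxyphenyl)-3-{[(3,4,5-trimethoxyphenyl)methoxy]methyl}butanoic acid | OC(=O)C[C@@H](Cc1cc(OC)c(OC)c(OC)c1)COCc1cc(OC)c(OC)c(OC)c1 | intermediate
15 | methyl (3R)-4-(3,4,5-trimethoxyphenyl)-3-{[(3,4,5-trimethoxyphenyl)methoxy]methyl}butanoate | COC(=O)C[C@@H](Cc1cc(OC)c(OC)c(OC)c1)COCc1cc(OC)c(OC)c(OC)c1 | intermediate
16 | methyl (3R)-2-benzoyl-4-(3,4,5-trimethoxyphenyl)-3-{[(3,4,5-trimethoxyphenyl)methoxy]methyl}butanoate (both C2 epimers) | COC(=O)C(C(=O)c1ccccc1)[C@@H](Cc1cc(OC)c(OC)c(OC)c1)COCc1cc(OC)c(OC)c(OC)c1 | intermediate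
17 | methyl (3R)-2-diazo-4-(3,4,5-trimethoxyphenyl)-3-{[(3,4,5-trimethoxyphenyl)methoxy]methyl}butanoate | COC(=O)C(=[N+]=[N-])[C@@H](Cc1cc(OC)c(OC)c(OC)c1)COCc1cc(OC)c(OC)c(OC)c1 | intermediate
18 | dirhodium tetrapivalate carbene at C2 of methyl (3R)-4-(3,4,5-trimethoxyphenyl)-3-{[(3,4,5-trimethoxyphenyl)methoxy]methyl}butanoate | COC(=O)C(=[Rh+2])[C@@H](Cc1cc(OC)c(OC)c(OC)c1)COCc1cc(OC)c(OC)c(OC)c1.[Rh+2].CC(C)(C)C(=O)[O-].CC(C)(C)C(=O)[O-].CC(C)(C)C(=O)[O-].CC(C)(C)C(=O)[O-] | intermediate
19 | methyl (2S,3S,4R)-2-(3,4,5-trimethoxyphenyl)-4-[(3,4,5-trimethoxyphenyl)methyl]oxolane-3-carboxylate | COc1cc(C[C@H]2CO[C@H](c3cc(OC)c(OC)c(OC)c3)[C@H]2C(=O)OC)cc(OC)c1OC | intermediate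
20 | [(2S,3R,4R)-2-(3,4,5-trimethoxyphenyl)-4-[(3,4,5-trimethoxyphenyl)methyl]oxolan-3-yl]methanol | COc1cc(C[C@H]2CO[C@H](c3cc(OC)c(OC)c(OC)c3)[C@H]2CO)cc(OC)c1OC | target

**Step count**

Total steps: 10. Longest linear sequence: 10 steps (from acid 1 to target 20).

**Steps most likely to fail**

Risk 1, step 9. The carbene may be lost through a 1,2-hydride shift from the tertiary C4–H (giving an alkene), or through electrophilic substitution on ring B, whose ortho carbon is also 1,5 to C3. Facial control at C2 and C3 may also be incomplete. Pivalate is preferred to triphenylacetate or fluorinated carboxylates because less electrophilic carbenes lean toward hydridic C–H bonds and away from arenes. If the ester emerges partly epimeric at C3, brief equilibration with NaOMe in MeOH before step 10 is the first remedy; the ester trans to the C2 aryl group is expected to be the more stable arrangement.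

The fallback sets out from alcohol 8 and comes back at target 20, forming the oxolane by C–O instead of C–C closure. Lemieux–Johnson cleavage of 8 (OsO4 cat., NaIO4, 2,6-lutidine, dioxane/H2O) should give the lactol (4R)-4-[(3,4,5-trimethoxyphenyl)methyl]oxolan-2-ol F1. Oxidation with PhI(OAc)2 and catalytic TEMPO in CH2Cl2 should give the lactone (4R)-4-[(3,4,5-trimethoxyphenyl)methyl]oxolan-2-one F2. Its lithium enolate (LiN(SiMe3)2, THF, −78 °C) is expected to add to 3,4,5-trimethoxybenzaldehyde anti to the C4 substituent, giving (3S,4R)-3-[hydroxy(3,4,5-trimethoxyphenyl)methyl]-4-[(3,4,5-trimethoxyphenyl)methyl]oxolan-2-one F3 as carbinol epimers. LiAlH4 in THF should reduce it to the triol (2R,3R)-2-[hydroxy(3,4,5-trimethoxyphenyl)methyl]-3-[(3,4,5-trimethoxyphenyl)methyl]butane-1,4-diol F4. Catalytic camphorsulfonic acid in CH2Cl2 should then ionise the benzylic carbinol, and the primary hydroxyl on the C4 side should close the oxolane with the aryl group trans to the C3 hydroxymethyl group, giving 20. The acid is kept mild and the time short so that ring B does not attack the benzylic cation.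

Risk 2, step 7. C-acylation under hot NaH may be incomplete, or the ester may self-condense, so that the activating benzoyl group is not installed cleanly.

The fallback sets out from ester 15 and comes back at diazo ester 17, building the diazo group from an amine instead of by acyl activation. The potassium enolate of 15 (KN(SiMe3)2, THF, −78 °C) is treated with 2,4,6-triisopropylbenzenesulfonyl azide and quenched with AcOH, which should give methyl (3R)-2-azido-4-(3,4,5-trimethoxyphenyl)-3-{[(3,4,5-trimethoxyphenyl)methoxy]methyl}butanoate F5 as C2 epimers. Staudinger reduction (PPh3, THF/H2O) should give methyl (3R)-2-amino-4-(3,4,5-trimethoxyphenyl)-3-{[(3,4,5-trimethoxyphenyl)methoxy]methyl}butanoate F6. Diazotisation with isopentyl nitrite and catalytic AcOH in warm CHCl3 should then give 17.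

Risk 3, step 2. Alkylation by allyl bromide may be slow at low temperature, so that the enolate decomposes or facial selectivity erodes on warming, lowering the enantiomeric purity of everything downstream.

The fallback sets out from chloride 9 and comes back at alcohol 8, with the roles of nucleophile and electrophile exchanged. (4R)-4-Benzyl-1,3-oxazolidin-2-one is acylated (n-BuLi, THF, −78 °C; pent-4-enoyl chloride) to (4R)-4-benzyl-3-(pent-4-enoyl)-1,3-oxazolidin-2-one F7. Its sodium enolate (NaN(SiMe3)2, THF, −78 °C) is alkylated with the more reactive benzylic halide 9 in the presence of Bu4NI, which should give (4R)-4-benzyl-3-{(2S)-2-[(3,4,5-trimethoxyphenyl)methyl]pent-4-enoyl}-1,3-oxazolidin-2-one F8. LiBH4 reduction as in step 3 should then give 8.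

**Further compounds**

F1 | step 9 | (4R)-4-[(3,4,5-trimethoxyphenyl)methyl]oxolan-2-ol | OC1C[C@@H](Cc2cc(OC)c(OC)c(OC)c2)CO1
F2 | step 9 | (4R)-4-[(3,4,5-trimethoxyphenyl)methyl]oxolan-2-one | O=C1C[C@@H](Cc2cc(OC)c(OC)c(OC)c2)CO1
F3 | step 9 | (3S,4R)-3-[hydroxy(3,4,5-trimethoxyphenyl)methyl]-4-[(3,4,5-trimethoxyphenyl)methyl]oxolan-2-one (carbinol epimers) | O=C1OC[C@H](Cc2cc(OC)c(OC)c(OC)c2)[C@H]1C(O)c1cc(OC)c(OC)c(OC)c1
F4 | step 9 | (2R,3R)-2-[hydroxy(3,4,5-trimethoxyphenyl)methyl]-3-[(3,4,5-trimethoxyphenyl)methyl]butane-1,4-diol (carbinol epimers) | COc1cc(C[C@H]([C@H](CO)C(O)c2cc(OC)c(OC)c(OC)c2)CO)cc(OC)c1OC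
F5 | step 7 | methyl (3R)-2-azido-4-(3,4,5-trimethoxyphenyl)-3-{[(3,4,5-trimethoxyphenyl)methoxy]methyl}butanoate (C2 epimers) | COC(=O)C(N=[N+]=[N-])[C@@H](Cc1cc(OC)c(OC)c(OC)c1)COCc1cc(OC)c(OC)c(OC)c1
F6 | step 7 | methyl (3R)-2-amino-4-(3,4,5-trimethoxyphenyl)-3-{[(3,4,5-trimethoxyphenyl)methoxy]methyl}butanoate (C2 epimers) | COC(=O)C(N)[C@@H](Cc1cc(OC)c(OC)c(OC)c1)COCc1cc(OC)c(OC)c(OC)c1
F7 | step 2 | (4R)-4-benzyl-3-(pent-4-enoyl)-1,3-oxazolidin-2-one | C=CCCC(=O)N1[C@H](Cc2ccccc2)COC1=O
F8 | step 2 | (4R)-4-benzyl-3-{(2S)-2-[(3,4,5-trimethoxyphenyl)methyl]pent-4-enoyl}-1,3-oxazolidin-2-one | C=CC[C@@H](Cc1cc(OC)c(OC)c(OC)c1)C(=O)N1[C@H](Cc2ccccc2)COC1=O
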